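**Plan**

1. Retrosynthesis: cut C2–C1' (ring B to C2), cut C8–CH2 of the side chain, then contract the pyranone ring by removing C3 (bonds C2–C3 and C3–C4), which leads back to 4,6-dimethoxybenzofuran-3(2H)-one; the side chain is cut at its Cα–CH2(prenyl) bond.
2. Forward: ring A and O1 come with the five-membered furanone; its silyl enol ether is cyclopropanated and the cyclopropane is opened oxidatively, so the six-membered pyranone ring arises by one-carbon ring expansion; then C8 iodination, 5-O-demethylation, Negishi coupling of the side chain, rhodium-catalysed arylation at C2 and MOM removal.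
3. Enabling feature: C2 is bonded to the ring oxygen O1 and lies two bonds from the C4 carbonyl, so the lower homologue O1–CH2–C(=O) enolises to an aromatic 3-siloxybenzofuran that takes up CH2 at its C2=C3 bond, and O1 then stabilises a radical at the future C2, so the bond shared by the cyclopropane and the furan ring breaks and the CH2 becomes C3.
4. Stereochemistry: C2 (S) comes from the chiral bisphosphine on rhodium in step 14; the side-chain centre comes from the oxazolidinone auxiliary in step 7.
5. Regiochemistry of ring A: O1 is fixed from the start, C8 is reached by iodination of the 5,7-dimethyl ether, and the peri 5-OMe is then cleaved by chelation.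

Key step: step 3

Remark: 1, 8, 9, 12 and 19 are taken as commercial; the side-chain centre is (S) up to 17 and (R) from 18 on with no change in space, because CH2–aryl ranks below isopropenyl whereas CH2–O, CH2–I and CH2–Zn rank above it; the facial sense in step 14 rests on the analogy stated there.

Abbreviations: TMS = trimethylsilyl; MOM = methoxymethyl; NIS, NBS = N-iodo-, N-bromosuccinimide; cod = cycloocta-1,5-diene; SPhos = 2-dicyclohexylphosphino-2',6'-dimethoxybiphenyl; RuPhos = 2-dicyclohexylphosphino-2',6'-diisopropoxybiphenyl; (S)-MeO-F12-BIPHEP = (S)-2,2'-bis[bis(3,4,5-trifluorophenyl)phosphino]-6,6'-dimethoxybiphenyl; binap = 2,2'-bis(diphenylphosphino)-1,1'-binaphthyl.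

**Route**

Step 1
Reactants: 1 4,6-dimethoxy-1-benzofuran-3(2H)-one
Product: 2 [(4,6-dimethoxy-1-benzofuran-3-yl)oxy]trimethylsilane
Conditions: Me3SiOTf, Et3N, CH2Cl2, 0 °C
Reagents that add atoms: trimethylsilyl trifluoromethanesulfonate, C[Si](C)(C)OS(=O)(=O)C(F)(F)F
Why: Silyl enol ether formation by soft enolisation of the 3-coumaranone is driven by the aromatic benzofuran that results, so O-silylation should be clean.

Step 2
Reactants: 2 [(4,6-dimethoxy-1-benzofuran-3-yl)oxy]trimethylsilane
Product: 3 racemic [(4,6-dimethoxy-1a,6b-dihydro-1H-cyclopropa[b][1]benzofuran-6b-yl)oxy]trimethylsilane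
Conditions: Et2Zn, CH2I2, CH2Cl2, 0 °C to rt
Reagents that add atoms: diiodomethane, C(I)I
Why: Furukawa-modified Simmons–Smith cyclopropanation, in which the electrophilic zinc carbenoid adds CH2 to the C2=C3 bond that carries two oxygen donors and is the only non-benzenoid alkene; the cis-fused product is racemic and both of its stereocentres are erased in step 3.

Step 3
Reactants: 3 racemic [(4,6-dimethoxy-1a,6b-dihydro-1H-cyclopropa[b][1]benzofuran-6b-yl)oxy]trimethylsilane
Product: 5 5,7-dimethoxy-4H-chromen-4-one, via 2-chlorochromanone 4 (not isolated)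
Conditions: FeCl3 (2.5 equiv), DMF, 0 °C to rt; then NaOAc, MeOH, reflux
Reagents that add atoms: none
Why: Saegusa-type oxidative ring expansion of a siloxycyclopropane: FeCl3 cleaves the O–Si bond and oxidises the cyclopropanolate by one electron to an alkoxy radical at C6b, whose β-scission breaks the bond shared by the cyclopropane and the five-membered oxygen ring (C1a–C6b) and not the outer C1–C6b bond, because the radical left at C1a is secondary and stabilised by the lone pair of the ring oxygen whereas the alternative is primary. Chlorine transfer from a second FeCl3 should give the 2-chlorochroman-4-one 4, an α-chloro ether that loses HCl with NaOAc to give chromone 5; the closest known reaction is the FeCl3/DMF then NaOAc conversion of 1-(trimethylsiloxy)bicyclo[4.1.0]heptane into cyclohept-2-enone. No ring is closed by cyclisation: the six-membered pyranone ring arises from the five-membered dihydrofuran ring of 3 when the zero-atom bridge of the bicyclo[3.1.0] unit breaks, which places the cyclopropane CH2 (future C3) between the O-bound carbon (future C2) and the carbinol carbon (future C4). No stereocentre is formed and the two of 3 are destroyed, so the racemic nature of 3 does not matter. The step needs regioselectivity (inner versus outer cyclopropane bond) and chemoselectivity (no oxidation of the dimethoxyarene); the first is secured by O1 on C1a, the second by DMF-moderated FeCl3 and by the acyl group that deactivates the arene as soon as the ketone appears.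

Step 4
Reactants: 5 5,7-dimethoxy-4H-chromen-4-one
Product: 6 8-iodo-5,7-dimethoxy-4H-chromen-4-one
Conditions: NIS, CF3CO2H (cat.), MeCN, 0 °C to rt
Reagents that add atoms: N-iodosuccinimide, O=C1CCC(=O)N1I
Why: Electrophilic aromatic iodination, expected at C8 because with O5 and O7 both alkylated this position (between O1 and the 7-OMe, para to the 5-OMe) is the less hindered activated site, C6 lies between two methoxy groups, and C3 of the vinylogous ester is far less nucleophilic than the trioxygenated benzene ring.

Step 5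
Reactants: 6 8-iodo-5,7-dimethoxy-4H-chromen-4-one
Product: 7 5-hydroxy-8-iodo-7-methoxy-4H-chromen-4-one
Conditions: BCl3 (1.5 equiv), CH2Cl2, −78 to 0 °C; aq. NaHCO3
Reagents that add atoms: none
Why: Chelation-controlled ether cleavage, in which BCl3 binds the C4 carbonyl and the peri 5-OMe in a six-membered chelate and removes only that methyl group, leaving the 7-OMe and the aryl iodide intact.

Step 6
Reactants: 8 (4S)-4-benzyl-1,3-oxazolidin-2-one; 9 3-methylbut-2-enoyl chloride
Product: 11 (4S)-4-benzyl-3-(3-methylbut-2-enoyl)-1,3-oxazolidin-2-one, via lithium oxazolidinide 10 (not isolated)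
Conditions: n-BuLi, THF, −78 °C; then 9, −78 to 0 °C
Reagents that add atoms: none
Why: N-Acylation of the lithiated oxazolidinone with the acid chloride (standard imide formation for the Evans auxiliary), which does not touch the auxiliary stereocentre.

Step 7
Reactants: 11 (4S)-4-benzyl-3-(3-methylbut-2-enoyl)-1,3-oxazolidin-2-one; 12 1-bromo-3-methylbut-2-ene
Product: 14 (4S)-4-benzyl-3-[(2S)-5-methyl-2-(prop-1-en-2-yl)hex-4-enoyl]-1,3-oxazolidin-2-one, via sodium dienolate 13 (not isolated)
Conditions: NaN(SiMe3)2, THF, −78 °C; then 12, −78 to −30 °C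
Reagents that add atoms: none
Why: Evans auxiliary alkylation through the chelated (Z)-dienolate formed by γ-deprotonation, in which prenyl bromide attacks the α-carbon on the face opposite the benzyl group and so should give the deconjugated α-prenyl imide with the (2S) centre (same facial sense as propionimide alkylations; only the group ranks differ).

Step 8
Reactants: 14 (4S)-4-benzyl-3-[(2S)-5-methyl-2-(prop-1-en-2-yl)hex-4-enoyl]-1,3-oxazolidin-2-one
Product: 15 (2S)-5-methyl-2-(prop-1-en-2-yl)hex-4-en-1-ol
Conditions: LiBH4, MeOH (1 equiv), Et2O, 0 °C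
Reagents that add atoms: none
Why: Reductive removal of the auxiliary by hydride attack at the exocyclic imide carbonyl gives the primary alcohol without touching the α-stereocentre or the two alkenes.

Step 9
Reactants: 15 (2S)-5-methyl-2-(prop-1-en-2-yl)hex-4-en-1-ol
Product: 16 (3S)-3-(iodomethyl)-2,6-dimethylhepta-1,5-diene
Conditions: PPh3, I2, imidazole, CH2Cl2, 0 °C to rt
Reagents that add atoms: iodine, I-I
Why: Appel-type iodination of the primary alcohol by SN2 at CH2, which does not involve the adjacent stereocentre.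

Step 10
Reactants: 16 (3S)-3-(iodomethyl)-2,6-dimethylhepta-1,5-diene; 7 5-hydroxy-8-iodo-7-methoxy-4H-chromen-4-one
Product: 18 5-hydroxy-7-methoxy-8-[(2R)-5-methyl-2-(prop-1-en-2-yl)hex-4-en-1-yl]-4H-chromen-4-one, via alkylzinc iodide 17 (not isolated)
Conditions: Zn dust, LiCl, THF, 40 °C; then 7, Pd(OAc)2 (3 mol %), SPhos (6 mol %), THF, rt to 45 °C, slow addition of 17
Reagents that add atoms: none
Why: Negishi sp3–sp2 coupling, in which LiCl-assisted zinc insertion gives the primary alkylzinc that transmetalates to the arylpalladium formed from the hindered aryl iodide; the bulky biarylphosphine favours reductive elimination over β-hydride elimination, alkylzinc halides tolerate the chelated phenol and the enone, and the β-stereocentre is not involved.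

Step 11
Reactants: 19 4-methoxybenzene-1,3-diol
Product: 20 1-methoxy-2,4-bis(methoxymethoxy)benzene
Conditions: MOMCl, i-Pr2NEt, CH2Cl2, 0 °C to rt
Reagents that add atoms: chloromethyl methyl ether, COCCl
Why: O-Alkylation of both phenols with the chloromethyl ether under amine base gives the bis-MOM acetal.

Step 12
Reactants: 20 1-methoxy-2,4-bis(methoxymethoxy)benzene
Product: 21 1-bromo-5-methoxy-2,4-bis(methoxymethoxy)benzene
Conditions: NBS, MeCN, 0 °C
Reagents that add atoms: N-bromosuccinimide, O=C1CCC(=O)N1Br
Why: Electrophilic aromatic bromination should go to the position ortho to one OMOM and para to the other, since the position between the two OMOM groups is hindered and the one next to OMe has only one activating ortho oxygen.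

Step 13
Reactants: 21 1-bromo-5-methoxy-2,4-bis(methoxymethoxy)benzene
Product: 24 [5-methoxy-2,4-bis(methoxymethoxy)phenyl]boronic acid, via aryllithium 22 (not isolated), via lithium triisopropoxyborate 23 (not isolated)
Conditions: n-BuLi, THF, −78 °C; B(Oi-Pr)3, −78 to 0 °C; aq. NH4Cl
Reagents that add atoms: triisopropyl borate, CC(C)OB(OC(C)C)OC(C)C; water, O
Why: Bromine–lithium exchange, borate trapping and mild hydrolysis (lithiation–borylation), with exchange at −78 °C faster than ortho-lithiation between the OMOM groups and an NH4Cl work-up that spares the MOM ethers.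

Step 14
Reactants: 18 5-hydroxy-7-methoxy-8-[(2R)-5-methyl-2-(prop-1-en-2-yl)hex-4-en-1-yl]-4H-chromen-4-one; 24 [5-methoxy-2,4-bis(methoxymethoxy)phenyl]boronic acid
Product: 25 (2S)-5-hydroxy-7-methoxy-2-[5-methoxy-2,4-bis(methoxymethoxy)phenyl]-8-[(2R)-5-methyl-2-(prop-1-en-2-yl)hex-4-en-1-yl]-2,3-dihydro-4H-chromen-4-one
Conditions: [Rh(OH)(cod)]2 (3 mol %), (S)-MeO-F12-BIPHEP (6.6 mol %), 24 (3 equiv, in portions), toluene/H2O (10:1), 35 °C
Reagents that add atoms: none
Why: Hayashi–Miyaura rhodium-catalysed asymmetric 1,4-addition of an arylboronic acid to a chromone, in which the aryl–rhodium complex of the (S)-bisphosphine inserts the C2=C3 bond from one face and water protonates the oxa-π-allyl rhodium, so C2 is set by the ligand; the (S)-ligand is expected to give (2S) by analogy with the (S)-3-arylcyclohexanones it gives from cyclohexenone (same arrangement in space), independent of the remote side-chain centre, and the base-free hydroxo-rhodium conditions avoid ring opening of the 5-hydroxyflavanone.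

Step 15
Reactants: 25 (2S)-5-hydroxy-7-methoxy-2-[5-methoxy-2,4-bis(methoxymethoxy)phenyl]-8-[(2R)-5-methyl-2-(prop-1-en-2-yl)hex-4-en-1-yl]-2,3-dihydro-4H-chromen-4-one
Product: 26 (2S)-2-(2,4-dihydroxy-5-methoxyphenyl)-5-hydroxy-7-methoxy-8-[(2R)-5-methyl-2-(prop-1-en-2-yl)hex-4-en-1-yl]-2,3-dihydro-4H-chromen-4-one
Conditions: HCl (2 M), MeOH, rt to 40 °C
Reagents that add atoms: none
Why: Acid-catalysed acetal cleavage of both MOM ethers with methanol as formaldehyde acceptor; flavanones open by base and not by dilute acid, so C2 should hold, and no free phenol flanks the side-chain alkenes, so no chroman formation is expected.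

**Compound list**

1 | 4,6-dimethoxy-1-benzofuran-3(2H)-one | COc1cc(OC)c2c(c1)OCC2=O | starting material
2 | [(4,6-dimethoxy-1-benzofuran-3-yl)oxy]trimethylsilane | COc1cc(OC)c2c(O[Si](C)(C)C)coc2c1 | intermediate
3 | racemic [(4,6-dimethoxy-1a,6b-dihydro-1H-cyclopropa[b][1]benzofuran-6b-yl)oxy]trimethylsilane | COc1cc(OC)c2c(c1)OC1CC12O[Si](C)(C)C | intermediate
4 | racemic 2-chloro-5,7-dimethoxy-2,3-dihydro-4H-chromen-4-one | O=C1CC(Cl)Oc2cc(OC)cc(OC)c12 | intermediate (not isolated)
5 | 5,7-dimethoxy-4H-chromen-4-one | O=c1ccoc2cc(OC)cc(OC)c12 | intermediate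
6 | 8-iodo-5,7-dimethoxy-4H-chromen-4-one | O=c1ccoc2c(I)c(OC)cc(OC)c12 | intermediate
7 | 5-hydroxy-8-iodo-7-methoxy-4H-chromen-4-one | O=c1ccoc2c(I)c(OC)cc(O)c12 | intermediate
8 | (4S)-4-benzyl-1,3-oxazolidin-2-one | O=C1N[C@@H](Cc2ccccc2)CO1 | starting material
9 | 3-methylbut-2-enoyl chloride | CC(C)=CC(=O)Cl | starting material
10 | lithium (4S)-4-benzyl-2-oxo-1,3-oxazolidin-3-ide | [Li+].O=C1[N-][C@@H](Cc2ccccc2)CO1 | intermediate (not isolated)
11 | (4S)-4-benzyl-3-(3-methylbut-2-enoyl)-1,3-oxazolidin-2-one | CC(C)=CC(=O)N1[C@@H](Cc2ccccc2)COC1=O | intermediate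
12 | 1-bromo-3-methylbut-2-ene | CC(C)=CCBr | starting material
13 | sodium (Z)-dienolate of 11 | [Na+].C=C(C)/C=C(\[O-])N1[C@@H](Cc2ccccc2)COC1=O | intermediate (not isolated)
14 | (4S)-4-benzyl-3-[(2S)-5-methyl-2-(prop-1-en-2-yl)hex-4-enoyl]-1,3-oxazolidin-2-one | C=C(C)[C@H](CC=C(C)C)C(=O)N1[C@@H](Cc2ccccc2)COC1=O | intermediate
15 | (2S)-5-methyl-2-(prop-1-en-2-yl)hex-4-en-1-ol | C=C(C)[C@H](CC=C(C)C)CO | intermediate
16 | (3S)-3-(iodomethyl)-2,6-dimethylhepta-1,5-diene | C=C(C)[C@H](CC=C(C)C)CI | intermediate
17 | iodo[(2S)-5-methyl-2-(prop-1-en-2-yl)hex-4-en-1-yl]zinc | C=C(C)[C@H](CC=C(C)C)C[Zn]I | intermediate (not isolated)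
18 | 5-hydroxy-7-methoxy-8-[(2R)-5-methyl-2-(prop-1-en-2-yl)hex-4-en-1-yl]-4H-chromen-4-one | C=C(C)[C@H](CC=C(C)C)Cc1c(OC)cc(O)c2c1occc2=O | intermediate
19 | 4-methoxybenzene-1,3-diol | COc1ccc(O)cc1O | starting material
20 | 1-methoxy-2,4-bis(methoxymethoxy)benzene | COCOc1ccc(OC)c(OCOC)c1 | intermediate
21 | 1-bromo-5-methoxy-2,4-bis(methoxymethoxy)benzene | COCOc1cc(OCOC)c(OC)cc1Br | intermediate
22 | [5-methoxy-2,4-bis(methoxymethoxy)phenyl]lithium | [Li]c1cc(OC)c(OCOC)cc1OCOC | intermediate (not isolated)
23 | lithium triisopropoxy[5-methoxy-2,4-bis(methoxymethoxy)phenyl]borate | [Li+].CC(C)O[B-](OC(C)C)(OC(C)C)c1cc(OC)c(OCOC)cc1OCOC | intermediate (not isolated)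
24 | [5-methoxy-2,4-bis(methoxymethoxy)phenyl]boronic acid | OB(O)c1cc(OC)c(OCOC)cc1OCOC | intermediate
25 | (2S)-5-hydroxy-7-methoxy-2-[5-methoxy-2,4-bis(methoxymethoxy)phenyl]-8-[(2R)-5-methyl-2-(prop-1-en-2-yl)hex-4-en-1-yl]-2,3-dihydro-4H-chromen-4-one | C=C(C)[C@H](CC=C(C)C)Cc1c(OC)cc(O)c2c1O[C@H](c1cc(OC)c(OCOC)cc1OCOC)CC2=O | intermediate
26 | (2S)-2-(2,4-dihydroxy-5-methoxyphenyl)-5-hydroxy-7-methoxy-8-[(2R)-5-methyl-2-(prop-1-en-2-yl)hex-4-en-1-yl]-2,3-dihydro-4H-chromen-4-one | C=C(C)[C@H](CC=C(C)C)Cc1c(OC)cc(O)c2c1O[C@H](c1cc(OC)c(O)cc1O)CC2=O | target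

**Step count and risks**

Total step count: 15.
Longest linear sequence: 8 steps (1, 2, 3, 4, 5, 10, 14, 15).

Steps most likely to fail:

Step 3. The oxidation may stop at silyl loss without C–C scission, the outer cyclopropane bond may open by protonolysis to a 2-methylbenzofuranone, or FeCl3 may couple or chlorinate the electron-rich arene. The fallback sets out from 2 and rejoins at 5, and replaces the one-electron opening by a two-electron one. Dibromocarbene (CHBr3, KOt-Bu, pentane, −20 °C to rt) adds to the C2=C3 bond of 2 to give [(1,1-dibromo-4,6-dimethoxy-1a,6b-dihydro-1H-cyclopropa[b][1]benzofuran-6b-yl)oxy]trimethylsilane F1, which is not isolated. It should open by the cyclopropyl-to-allyl cation pathway, losing bromide and the silyl group, to give 3-bromo-5,7-dimethoxy-4H-chromen-4-one F2. Hydrodebromination (Pd(PPh3)4, HCO2Na, DMF, 90 °C) then gives 5.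

Step 10. Slow oxidative addition into the di-ortho-substituted, electron-rich aryl iodide may let protonolysis of the alkylzinc by the phenol and β-hydride elimination from the alkylpalladium take over. The fallback sets out from 16 and rejoins at 18, and moves the alkyl group from zinc to boron. Iodine–lithium exchange (t-BuLi, Et2O, −78 °C), B(OMe)3 and aqueous KHF2 convert 16 into potassium trifluoro[(2S)-5-methyl-2-(prop-1-en-2-yl)hex-4-en-1-yl]borate F3, a bench-stable salt that is indifferent to the phenol. Suzuki–Miyaura B-alkyl coupling of F3 with 7 (Pd(OAc)2, RuPhos, K2CO3, toluene/H2O, 80 °C) gives 18.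

Step 14. Protodeboronation of the electron-rich ortho-alkoxy boronic acid in the aqueous medium may outrun the slow insertion of the hindered aryl–rhodium into the vinylogous ester. The fallback sets out from 18 and 21 and rejoins at 25, and replaces the protic boron transmetalation by an aprotic zinc one with silyl trapping. Chromone 18 is silylated at O5 (Me3SiCl, Et3N, THF) to give 7-methoxy-8-[(2R)-5-methyl-2-(prop-1-en-2-yl)hex-4-en-1-yl]-5-(trimethylsilyloxy)-4H-chromen-4-one F4. Bromide 21 is taken through aryllithium 22 and ZnCl2 to chloro[5-methoxy-2,4-bis(methoxymethoxy)phenyl]zinc F5. Rhodium-catalysed asymmetric 1,4-addition of F5 to F4 ([RhCl((S)-binap)]2, Me3SiCl, THF, 20 °C) should trap the adduct as (2S)-7-methoxy-2-[5-methoxy-2,4-bis(methoxymethoxy)phenyl]-8-[(2R)-5-methyl-2-(prop-1-en-2-yl)hex-4-en-1-yl]-4,5-bis(trimethylsilyloxy)-2H-chromene F6. Dilute citric acid then hydrolyses both silyl groups to give 25.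

Further compounds
F1 | step 3 | [(1,1-dibromo-4,6-dimethoxy-1a,6b-dihydro-1H-cyclopropa[b][1]benzofuran-6b-yl)oxy]trimethylsilane | COc1cc(OC)c2c(c1)OC1C(Br)(Br)C12O[Si](C)(C)C
F2 | step 3 | 3-bromo-5,7-dimethoxy-4H-chromen-4-one | O=c1c(Br)coc2cc(OC)cc(OC)c12
F3 | step 10 | potassium trifluoro[(2S)-5-methyl-2-(prop-1-en-2-yl)hex-4-en-1-yl]borate | [K+].C=C(C)[C@H](CC=C(C)C)C[B-](F)(F)F
F4 | step 14 | 7-methoxy-8-[(2R)-5-methyl-2-(prop-1-en-2-yl)hex-4-en-1-yl]-5-(trimethylsilyloxy)-4H-chromen-4-one | C=C(C)[C@H](CC=C(C)C)Cc1c(OC)cc(O[Si](C)(C)C)c2c1occc2=O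
F5 | step 14 | chloro[5-methoxy-2,4-bis(methoxymethoxy)phenyl]zinc | Cl[Zn]c1cc(OC)c(OCOC)cc1OCOC
F6 | step 14 | (2S)-7-methoxy-2-[5-methoxy-2,4-bis(methoxymethoxy)phenyl]-8-[(2R)-5-methyl-2-(prop-1-en-2-yl)hex-4-en-1-yl]-4,5-bis(trimethylsilyloxy)-2H-chromene | C=C(C)[C@H](CC=C(C)C)Cc1c(OC)cc(O[Si](C)(C)C)c2c1O[C@H](c1cc(OC)c(OCOC)cc1OCOC)C=C2O[Si](C)(C)C
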